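## The problem

The target is a (3R)-isoflavanone: a chroman-4-one (ring A fused to ring C) with a hydroxyl at C7 and, at C3, a pentasubstituted ring B (2',3'-dihydroxy, 4'-methoxy, 5'-prenyl). Ring C is joined to ring A by the O1–C8a and C4–C4a bonds and to ring B by C3–C1'; its last atom, C2, is a methylene between O1 and C3. The only stereocentre, C3, is benzylic and alpha to the C4 ketone. Nothing in the molecule can control it, and it is lost by enolisation in base and, more slowly, in acid, so it has to be set by a reagent, late, and followed only by operations that do not enolise the ketone. The prenyl double bond excludes hydrogenolysis and strong protic or Lewis acids, the free catechol excludes oxidants, and the 2'-hydroxyl can add to C4 and lose water under forcing acid. Ring A has no oxygen at C5, so the site of acylation on the resorcinol-type ring must be fixed by a group that can be removed afterwards, and ring B needs its prenyl group placed at C5', next to the methoxy group. The enabling feature is that O1 and the C4 acyl carbon sit on neighbouring ring A carbons, C8a and C4a. That is the pattern an aryne leaves when it inserts into the O–C(=O) unit of a carboxylic acid, and with a 2-arylacrylic acid the methylene ends up where C2 is needed.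

## Retrosynthesis

**C3–H bond, last.** Target 26 is traced to the achiral per-silylated enol ether 24, in which C3 is planar. Cutting the C3–H bond last means only methanolysis of aryl trimethylsilyl ethers follows the stereo-defining step (through 25, not isolated). Setting C3 during ring closure would leave an acid deprotection after it and put the configuration at risk. The forward step asks a chiral Brønsted acid to protonate one face of a 3-aryl-4-silyloxy-2H-chromene. Enol ether 24 comes from racemic triol 23 by silylation of the three phenols and the ketone in one operation.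

**Protecting groups and the chlorine, at the racemic stage.** Triol 23 is traced to the tris-MOM ether 22 and this to the 5-chloro compound 21. Acidic methanolysis and palladium hydride chemistry are both placed before C3 is set, where enolisation costs nothing. The chlorine is kept because of what it does in the next cut.

**Ring C by aryne insertion.** Chromanone 21 is cut at O1–C8a, C4–C4a and O1–C2, giving the ortho-silylaryl triflate 7 and the 2-arylacrylic acid 18. The neighbouring cuts are acylation of a resorcinol ether by an arylacetic acid, or addition of an aryl metal to an arylacetic acid derivative. The first needs Lewis acids that MOM ethers and the prenyl group will not stand; both form one bond at a time and still need a separate methylenation on the ketone. The aryne cut makes three bonds from two fragments of similar size and uses only fluoride. The forward reaction must put oxygen at C8a and the acyl group at C4a. A chlorine at C5 of the aryne (19) secures this, because the carboxylate then adds to the remote aryne carbon and the aryl anion forms next to chlorine.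

**Acrylic acid 18.** The methylene is cut back to formaldehyde and methyl arylacetate 16 (through acrylate 17). The acetate carbon chain is cut to aldehyde 13 through acid 15 and nitrile 14, a one-carbon homologation. This keeps the aldehyde carbon of the commercial starting material as C1'-bound carbon and needs no acid, which the MOM ethers would not survive.

**Prenyl group.** Aldehyde 13 is cut at the C5'–CH2 bond to aryl bromide 10 and prenyl bromide 11. Bromide 10 comes from 2,3-dihydroxy-4-methoxybenzaldehyde 8 through bromophenol 9. C5 of 8 is para to the C2 hydroxyl, ortho to the methoxy group and meta to the aldehyde, so electrophilic bromination should go there alone. A Claisen route would need one catechol hydroxyl singled out first.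

**Aryne precursor 7.** The MOM group is cut to phenol 6, and the triflate and C–Si bond are traced through a retro-Brook rearrangement to the bis-silyl ether 3 of 4-bromo-5-chlororesorcinol 2, made from 5-chlororesorcinol 1. One bromination breaks the symmetry. Only the oxygen ortho to bromine can pass its silyl group to carbon and become the phenoxide that is triflated, so the two hydroxyls are told apart without a selective protection.

## Roads not taken

**Alternative 1: rhodium carbene C–H insertion into the ring A methoxy group.** The cut is C2–C3. A diaryl diazoketone A2 with a methoxy group ortho to the ketone on ring A would be decomposed by a chiral divalent rhodium carboxylate such as Rh2(S-PTTL)4. The carbene at C3 would insert into a C–H bond of the OCH3 group, closing ring C and setting C3 to give the tris-TBS ether A1.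
- Merits: ring closure and stereocentre come in one catalytic step, no directing chlorine is needed, and the end game is one deprotection.
- Weak points: the carbene is flanked by a ketone and by an ether oxygen five atoms away, so oxonium ylide formation followed by a 1,2-methyl shift to a 2-aryl-2-methylbenzofuranone competes. So do Wolff rearrangement and cyclopropanation of the prenyl alkene. Six-ring C–H insertion of a ketone-substituted carbene with high enantiocontrol is not a settled reaction. The TBS groups of A1 would come off with fluoride, which is basic enough to endanger C3.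
- Comparison: this road is shorter after the key step and sets C3 directly, which the chosen plan does not. The chosen plan sets against it a ring-forming step of a known type and a stereo-defining step that is the last operation.

**Alternative 2: intramolecular Stetter reaction onto a ring B ortho-quinone methide.** The cut is C3–C4. In aldehyde A4, CsF would free the C2' phenoxide, acetate would leave to give the ortho-quinone methide, and a chiral triazolium-derived carbene would turn the ring A aldehyde into an acyl anion. This adds 6-exo-trig to C3 and gives A3 with the 2'-hydroxyl already free.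
- Merits: C3 is set in the C–C bond-forming step and one deprotection is saved.
- Weak points: A4 needs the 2'- and 3'-oxygens of the catechol differentiated, a problem the chosen plan never meets. The quinone methide can oligomerise or be trapped by fluoride. The product is an enolisable α-aryl ketone born in a basic medium (carbene, CsF, phenoxide), so its configuration is unlikely to last in the flask. Two MOM groups must still be removed in acid afterwards.
- Comparison: it is more direct on paper, but it puts the labile centre into the very conditions that destroy it. The chosen plan keeps C3 planar until the end.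

**Alternative 3: oxa-Michael ring closure with catalytic enantioselective protonation.** The cut is O1–C2. A cinchona-derived squaramide–amine would make the ring A phenol of enone A6 add to the methylene terminus and then protonate the enol at C3, giving the tris-MOM ether A5.
- Merits: this is the shortest road. A6 comes from a deoxybenzoin by methylenation, without an aryne precursor, a chlorine or a dechlorination, and the ring closure is the same O1–C2 bond that the chosen plan forms.
- Weak points: an ortho-hydroxyaryl vinyl ketone cyclises readily without any catalyst, so the background reaction is racemic. The amine catalyst can epimerise the product. The three MOM groups of A5 must be removed in acid after C3 is set.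
- Comparison: in step count this road is better. The chosen plan sets against it the separation of ring formation from stereocontrol, with the asymmetric step moved behind the deprotection, and a convergent key step that joins two fragments through three bonds.

Key step: step 13

Assumption 1: bromination of 5-chlororesorcinol is taken to occur once, at C4 (ortho to one hydroxyl, para to the other), as is usual for 5-substituted resorcinols.

Assumption 2: which antipode of the chiral acid gives the 3R ketone is to be fixed by a trial with either antipode; the route is written for the antipode that gives 3R.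

## Route

Step 1
Reactants: 1 5-chlororesorcinol
Product: 2 4-bromo-5-chlorobenzene-1,3-diol
Conditions: NBS, MeCN, −30 to 0 °C
Reagents that add atoms: N-bromosuccinimide, O=C1CCC(=O)N1Br
Why: Electrophilic aromatic bromination; C4 is ortho to one hydroxyl and para to the other and less crowded than C2 between the hydroxyls, and low temperature with one equivalent should limit a second bromination.

Step 2
Reactants: 2 4-bromo-5-chlorobenzene-1,3-diol
Product: 3 4-bromo-5-chloro-1,3-bis(trimethylsilyloxy)benzene
Conditions: HMDS, THF, 70 °C; evaporate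
Reagents that add atoms: hexamethyldisilazane, C[Si](C)(C)N[Si](C)(C)C
Why: O-silylation of phenols with hexamethyldisilazane; ammonia is the only by-product, so the crude ether can be used after evaporation.

Step 3
Reactants: 3 4-bromo-5-chloro-1,3-bis(trimethylsilyloxy)benzene
Product: 6 3-chloro-5-hydroxy-2-(trimethylsilyl)phenyl trifluoromethanesulfonate, via lithium silylphenoxide 4 (not isolated), via silyl ether triflate 5 (not isolated)
Conditions: n-BuLi, THF, −78 °C; Tf2O, −78 to 0 °C; then MeOH, citric acid, rt
Reagents that add atoms: trifluoromethanesulfonic anhydride, O=S(=O)(OS(=O)(=O)C(F)(F)F)C(F)(F)F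
Why: Bromine–lithium exchange followed by retro-Brook rearrangement moves the silyl group from the ortho oxygen to carbon and leaves phenoxide 4, the only oxygen that Tf2O can triflate. The remaining aryl silyl ether of 5 is methanolysed under weak acid that leaves the C–Si bond intact.

Step 4
Reactants: 6 3-chloro-5-hydroxy-2-(trimethylsilyl)phenyl trifluoromethanesulfonate
Product: 7 3-chloro-5-(methoxymethoxy)-2-(trimethylsilyl)phenyl trifluoromethanesulfonate
Conditions: MOMCl, i-Pr2NEt, CH2Cl2, 0 °C to rt
Reagents that add atoms: chloromethyl methyl ether, COCCl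
Why: O-alkylation of a phenol with MOMCl and a hindered amine; no fluoride is present, so the silyl triflate is untouched.

Step 5
Reactants: 8 2,3-dihydroxy-4-methoxybenzaldehyde
Product: 9 5-bromo-2,3-dihydroxy-4-methoxybenzaldehyde
Conditions: Br2, NaOAc, AcOH, rt
Reagents that add atoms: bromine, BrBr
Why: Electrophilic aromatic bromination; C5 is para to the C2 hydroxyl, ortho to the methoxy group and meta to the aldehyde, whereas C6 is ortho to the deactivating aldehyde.

Step 6
Reactants: 9 5-bromo-2,3-dihydroxy-4-methoxybenzaldehyde
Product: 10 5-bromo-4-methoxy-2,3-bis(methoxymethoxy)benzaldehyde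
Conditions: MOMCl, i-Pr2NEt, CH2Cl2, 0 to 40 °C
Reagents that add atoms: chloromethyl methyl ether, COCCl
Why: Double O-alkylation of the catechol; MOM ethers are chosen because they withstand organolithiums, base and fluoride in all later steps.

Step 7
Reactants: 10 5-bromo-4-methoxy-2,3-bis(methoxymethoxy)benzaldehyde; 11 prenyl bromide (1-bromo-3-methylbut-2-ene)
Product: 13 4-methoxy-2,3-bis(methoxymethoxy)-5-(3-methylbut-2-en-1-yl)benzaldehyde, via lithium α-amino alkoxide 12 (not isolated)
Conditions: LiN(Me)CH2CH2NMe2 (from the amine and n-BuLi), THF, −20 °C; n-BuLi, −78 °C; CuBr·SMe2 (cat.), 11, −78 to 0 °C; aq. NH4Cl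
Reagents that add atoms: none
Why: The aldehyde is masked in the flask as α-amino alkoxide 12, bromine–lithium exchange gives the aryllithium, and copper-catalysed allylation with the primary bromide gives the linear prenyl arene. Aqueous work-up returns the aldehyde.

Step 8
Reactants: 13 4-methoxy-2,3-bis(methoxymethoxy)-5-(3-methylbut-2-en-1-yl)benzaldehyde
Product: 14 2-[4-methoxy-2,3-bis(methoxymethoxy)-5-(3-methylbut-2-en-1-yl)phenyl]acetonitrile
Conditions: TosMIC, t-BuOK, DME, −40 °C; then MeOH, 65 °C
Reagents that add atoms: tosylmethyl isocyanide, Cc1ccc(cc1)S(=O)(=O)C[N+]#[C-]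
Why: Van Leusen reductive cyanation: the TosMIC anion adds to the aldehyde, and methanolysis of the formamide with loss of sulfinate gives the homologous nitrile under basic conditions that spare MOM ethers and the alkene.

Step 9
Reactants: 14 2-[4-methoxy-2,3-bis(methoxymethoxy)-5-(3-methylbut-2-en-1-yl)phenyl]acetonitrile
Product: 15 2-[4-methoxy-2,3-bis(methoxymethoxy)-5-(3-methylbut-2-en-1-yl)phenyl]acetic acid
Conditions: KOH, EtOH/H2O, 85 °C; then 1 M HCl to pH 3, 0 °C
Reagents that add atoms: water, O; potassium hydroxide, [K+].[OH-]
Why: Alkaline hydrolysis of a nitrile to the carboxylate; MOM ethers and the prenyl group are stable to hydroxide, and the brief cold acidification should not cleave the acetals.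

Step 10
Reactants: 15 2-[4-methoxy-2,3-bis(methoxymethoxy)-5-(3-methylbut-2-en-1-yl)phenyl]acetic acid
Product: 16 methyl 2-[4-methoxy-2,3-bis(methoxymethoxy)-5-(3-methylbut-2-en-1-yl)phenyl]acetate
Conditions: MeI, K2CO3, DMF, rt
Reagents that add atoms: iodomethane, CI
Why: Carboxylate O-alkylation; it avoids the acid of a Fischer esterification.

Step 11
Reactants: 16 methyl 2-[4-methoxy-2,3-bis(methoxymethoxy)-5-(3-methylbut-2-en-1-yl)phenyl]acetate
Product: 17 methyl 2-[4-methoxy-2,3-bis(methoxymethoxy)-5-(3-methylbut-2-en-1-yl)phenyl]prop-2-enoate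
Conditions: (CH2O)n, K2CO3, Bu4NI, toluene, 80 °C
Reagents that add atoms: paraformaldehyde (formaldehyde), C=O
Why: Aldol addition of the arylacetate enolate to formaldehyde followed by dehydration, the standard α-methylenation of arylacetic esters.

Step 12
Reactants: 17 methyl 2-[4-methoxy-2,3-bis(methoxymethoxy)-5-(3-methylbut-2-en-1-yl)phenyl]prop-2-enoate
Product: 18 2-[4-methoxy-2,3-bis(methoxymethoxy)-5-(3-methylbut-2-en-1-yl)phenyl]prop-2-enoic acid
Conditions: LiOH, THF/H2O, 0 °C to rt; then 1 M HCl to pH 3, 0 °C
Reagents that add atoms: lithium hydroxide, [Li+].[OH-]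
Why: Saponification of a methyl ester; low temperature keeps conjugate addition of hydroxide to the acrylate slow.

Step 13
Reactants: 7 3-chloro-5-(methoxymethoxy)-2-(trimethylsilyl)phenyl trifluoromethanesulfonate; 18 2-[4-methoxy-2,3-bis(methoxymethoxy)-5-(3-methylbut-2-en-1-yl)phenyl]prop-2-enoic acid
Product: 21 racemic 5-chloro-3-[4-methoxy-2,3-bis(methoxymethoxy)-5-(3-methylbut-2-en-1-yl)phenyl]-7-(methoxymethoxy)chroman-4-one, via aryne 19 (not isolated), via caesium acylphenoxide 20 (not isolated)
Conditions: CsF, THF, 125 °C (sealed tube), 7 in excess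
Reagents that add atoms: none
Why: Fluoride removes the silyl group of 7 and triflate leaves, giving aryne 19. The caesium carboxylate of 18 adds to the aryne carbon remote from chlorine (future C8a), because the aryl anion then sits at C4a next to the inductively stabilising chlorine, a bias that outweighs the weak opposite one of the C7 alkoxy group. The C4a anion attacks the carbonyl of the aryl ester just formed, and the four-membered alkoxide opens to the ortho-acyl phenoxide 20 (C8a–O1 and C4–C4a bonds). Phenoxide 20 closes ring C by 6-endo-trig oxa-Michael addition to the unsubstituted methylene (O1–C2 bond), and the enolate is protonated by the acid present. The closest known reaction type is the fluoride-induced insertion of arynes into carboxylic acids to give ortho-hydroxyaryl ketones, which with acrylic acids runs on to chroman-4-ones under the same conditions. C3 arises by unselective protonation and is racemic here; it is set in step 17. The step needs regioselective carboxylate addition, secured by the C5 chlorine, and acyl transfer faster than protonation of the aryl anion or loss of chloride, secured by the intramolecular transfer and the high temperature. MOM ethers, the methyl ether and the prenyl group are inert to CsF.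

Step 14
Reactants: 21 racemic 5-chloro-3-[4-methoxy-2,3-bis(methoxymethoxy)-5-(3-methylbut-2-en-1-yl)phenyl]-7-(methoxymethoxy)chroman-4-one
Product: 22 racemic 3-[4-methoxy-2,3-bis(methoxymethoxy)-5-(3-methylbut-2-en-1-yl)phenyl]-7-(methoxymethoxy)chroman-4-one
Conditions: Pd(OAc)2, 2-dicyclohexylphosphino-2',4',6'-triisopropylbiphenyl (XPhos), HCO2Na, DMF, 80 °C
Reagents that add atoms: none
Why: Palladium-catalysed transfer hydrodehalogenation; the C–Cl bond ortho to the ketone is activated for oxidative addition, and formate gives the palladium hydride without hydrogen gas, which should leave the trisubstituted alkene alone.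

Step 15
Reactants: 22 racemic 3-[4-methoxy-2,3-bis(methoxymethoxy)-5-(3-methylbut-2-en-1-yl)phenyl]-7-(methoxymethoxy)chroman-4-one
Product: 23 racemic 3-[2,3-dihydroxy-4-methoxy-5-(3-methylbut-2-en-1-yl)phenyl]-7-hydroxychroman-4-one
Conditions: 2 M HCl, MeOH/THF, 40 °C
Reagents that add atoms: none
Why: Acid-catalysed methanolysis of aryl MOM ethers, done while C3 is still racemic so that enolisation is harmless. The prenyl group has no free ortho hydroxyl to cyclise onto, and the mild temperature should keep cyclodehydration of the 2'-hydroxyl onto C4 slow.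

Step 16
Reactants: 23 racemic 3-[2,3-dihydroxy-4-methoxy-5-(3-methylbut-2-en-1-yl)phenyl]-7-hydroxychroman-4-one
Product: 24 3-[4-methoxy-5-(3-methylbut-2-en-1-yl)-2,3-bis(trimethylsilyloxy)phenyl]-4,7-bis(trimethylsilyloxy)-2H-chromene
Conditions: TMSOTf, Et3N, CH2Cl2, 0 °C to rt; evaporate, extract into pentane, filter under argon
Reagents that add atoms: trimethylsilyl trifluoromethanesulfonate, C[Si](C)(C)OS(=O)(=O)C(F)(F)F
Why: Silylation of the three phenols and soft enolisation of the α-aryl ketone to its silyl enol ether; only C3 can enolise, and it becomes planar.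

Step 17
Reactants: 24 3-[4-methoxy-5-(3-methylbut-2-en-1-yl)-2,3-bis(trimethylsilyloxy)phenyl]-4,7-bis(trimethylsilyloxy)-2H-chromene
Product: 26 (3R)-3-[2,3-dihydroxy-4-methoxy-5-(3-methylbut-2-en-1-yl)phenyl]-7-hydroxychroman-4-one, via tris(trimethylsilyl) ether 25 (not isolated)
Conditions: 3,3'-bis(2,4,6-triisopropylphenyl)-1,1'-binaphthyl-2,2'-diyl N-triflyl thiophosphoramide (antipode giving 3R, 5 mol%), PhOH, toluene, rt; then MeOH, citric acid, 0 °C
Reagents that add atoms: none
Why: Catalytic enantioselective protonation of a silyl enol ether of a 2-aryl cyclic ketone: the chiral acid delivers the proton to one face of C3 within a chiral ion pair, and phenol takes up the silyl group and regenerates the acid. The configuration at C3 is controlled by the catalyst antipode alone. The aryl silyl ethers of 25 are then methanolysed under weak acid that does not enolise the ketone.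

## Compound list

1 | 5-chlororesorcinol | Oc1cc(O)cc(Cl)c1 | starting material
2 | 4-bromo-5-chlorobenzene-1,3-diol | Oc1cc(O)c(Br)c(Cl)c1 | intermediate
3 | 4-bromo-5-chloro-1,3-bis(trimethylsilyloxy)benzene | C[Si](C)(C)Oc1cc(O[Si](C)(C)C)c(Br)c(Cl)c1 | intermediate
4 | lithium 3-chloro-2-(trimethylsilyl)-5-(trimethylsilyloxy)phenoxide | [Li+].[O-]c1cc(O[Si](C)(C)C)cc(Cl)c1[Si](C)(C)C | intermediate
5 | 3-chloro-2-(trimethylsilyl)-5-(trimethylsilyloxy)phenyl trifluoromethanesulfonate | C[Si](C)(C)Oc1cc(Cl)c([Si](C)(C)C)c(OS(=O)(=O)C(F)(F)F)c1 | intermediate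
6 | 3-chloro-5-hydroxy-2-(trimethylsilyl)phenyl trifluoromethanesulfonate | Oc1cc(Cl)c([Si](C)(C)C)c(OS(=O)(=O)C(F)(F)F)c1 | intermediate
7 | 3-chloro-5-(methoxymethoxy)-2-(trimethylsilyl)phenyl trifluoromethanesulfonate | COCOc1cc(Cl)c([Si](C)(C)C)c(OS(=O)(=O)C(F)(F)F)c1 | intermediate
8 | 2,3-dihydroxy-4-methoxybenzaldehyde | COc1ccc(C=O)c(O)c1O | starting material
9 | 5-bromo-2,3-dihydroxy-4-methoxybenzaldehyde | COc1c(Br)cc(C=O)c(O)c1O | intermediate
10 | 5-bromo-4-methoxy-2,3-bis(methoxymethoxy)benzaldehyde | COCOc1c(C=O)cc(Br)c(OC)c1OCOC | intermediate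
11 | prenyl bromide (1-bromo-3-methylbut-2-ene) | CC(C)=CCBr | starting material
12 | lithium [5-bromo-4-methoxy-2,3-bis(methoxymethoxy)phenyl]{[2-(dimethylamino)ethyl](methyl)amino}methanolate (racemic) | [Li+].[O-]C(N(C)CCN(C)C)c1cc(Br)c(OC)c(OCOC)c1OCOC | intermediate
13 | 4-methoxy-2,3-bis(methoxymethoxy)-5-(3-methylbut-2-en-1-yl)benzaldehyde | COCOc1c(C=O)cc(CC=C(C)C)c(OC)c1OCOC | intermediate
14 | 2-[4-methoxy-2,3-bis(methoxymethoxy)-5-(3-methylbut-2-en-1-yl)phenyl]acetonitrile | COCOc1c(CC#N)cc(CC=C(C)C)c(OC)c1OCOC | intermediate
15 | 2-[4-methoxy-2,3-bis(methoxymethoxy)-5-(3-methylbut-2-en-1-yl)phenyl]acetic acid | COCOc1c(CC(=O)O)cc(CC=C(C)C)c(OC)c1OCOC | intermediate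
16 | methyl 2-[4-methoxy-2,3-bis(methoxymethoxy)-5-(3-methylbut-2-en-1-yl)phenyl]acetate | COCOc1c(CC(=O)OC)cc(CC=C(C)C)c(OC)c1OCOC | intermediate
17 | methyl 2-[4-methoxy-2,3-bis(methoxymethoxy)-5-(3-methylbut-2-en-1-yl)phenyl]prop-2-enoate | COCOc1c(C(=C)C(=O)OC)cc(CC=C(C)C)c(OC)c1OCOC | intermediate
18 | 2-[4-methoxy-2,3-bis(methoxymethoxy)-5-(3-methylbut-2-en-1-yl)phenyl]prop-2-enoic acid | COCOc1c(C(=C)C(=O)O)cc(CC=C(C)C)c(OC)c1OCOC | intermediate
19 | 3-chloro-5-(methoxymethoxy)-1,2-didehydrobenzene (aryne) | COCOC1=CC#CC(Cl)=C1 | intermediate
20 | caesium 3-chloro-5-(methoxymethoxy)-2-{2-[4-methoxy-2,3-bis(methoxymethoxy)-5-(3-methylbut-2-en-1-yl)phenyl]prop-2-enoyl}phenoxide | [Cs+].[O-]c1cc(OCOC)cc(Cl)c1C(=O)C(=C)c1cc(CC=C(C)C)c(OC)c(OCOC)c1OCOC | intermediate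
21 | racemic 5-chloro-3-[4-methoxy-2,3-bis(methoxymethoxy)-5-(3-methylbut-2-en-1-yl)phenyl]-7-(methoxymethoxy)chroman-4-one | COc1c(CC=C(C)C)cc(C2COc3cc(OCOC)cc(Cl)c3C2=O)c(OCOC)c1OCOC | intermediate
22 | racemic 3-[4-methoxy-2,3-bis(methoxymethoxy)-5-(3-methylbut-2-en-1-yl)phenyl]-7-(methoxymethoxy)chroman-4-one | COc1c(CC=C(C)C)cc(C2COc3cc(OCOC)ccc3C2=O)c(OCOC)c1OCOC | intermediate
23 | racemic 3-[2,3-dihydroxy-4-methoxy-5-(3-methylbut-2-en-1-yl)phenyl]-7-hydroxychroman-4-one | COc1c(CC=C(C)C)cc(C2COc3cc(O)ccc3C2=O)c(O)c1O | intermediate
24 | 3-[4-methoxy-5-(3-methylbut-2-en-1-yl)-2,3-bis(trimethylsilyloxy)phenyl]-4,7-bis(trimethylsilyloxy)-2H-chromene | COc1c(CC=C(C)C)cc(C2=C(O[Si](C)(C)C)c3ccc(O[Si](C)(C)C)cc3OC2)c(O[Si](C)(C)C)c1O[Si](C)(C)C | intermediate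
25 | (3R)-3-[4-methoxy-5-(3-methylbut-2-en-1-yl)-2,3-bis(trimethylsilyloxy)phenyl]-7-(trimethylsilyloxy)chroman-4-one | COc1c(CC=C(C)C)cc([C@@H]2COc3cc(O[Si](C)(C)C)ccc3C2=O)c(O[Si](C)(C)C)c1O[Si](C)(C)C | intermediate
26 | (3R)-3-[2,3-dihydroxy-4-methoxy-5-(3-methylbut-2-en-1-yl)phenyl]-7-hydroxychroman-4-one | COc1c(CC=C(C)C)cc([C@@H]2COc3cc(O)ccc3C2=O)c(O)c1O | target

## Step count and risks

Total: 17 steps. Longest linear sequence: 13 steps (steps 5 to 12, then 13 to 17, from aldehyde 8). The aryne branch is four steps (1 to 4).

**Step 13 (key step).** The ortho-chloroaryl anion may be protonated before it transfers the acyl group, which stops the sequence at simple O-arylation of the acid. The 2-arylacrylate may dimerise or polymerise at 125 °C, and the excess aryne may arylate the enolate of the product. The chlorine makes the anion less nucleophilic than in the parent case, and this is the main uncertainty. Fallback, from ester 16 to triol 23: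
- Amidation of 16 with N,O-dimethylhydroxylamine hydrochloride and i-PrMgCl gives N-methoxy-N-methyl-2-[4-methoxy-2,3-bis(methoxymethoxy)-5-(3-methylbut-2-en-1-yl)phenyl]acetamide F1.
- 1-Bromo-2,4-bis(methoxymethoxy)benzene F2 (MOMCl and i-Pr2NEt on commercial 4-bromoresorcinol) is lithiated with n-BuLi at −78 °C and added to F1, giving the deoxybenzoin 1-[2,4-bis(methoxymethoxy)phenyl]-2-[4-methoxy-2,3-bis(methoxymethoxy)-5-(3-methylbut-2-en-1-yl)phenyl]ethan-1-one F3.
- Mannich methylenation with bis(dimethylamino)methane and acetic anhydride gives the enone 1-[2,4-bis(methoxymethoxy)phenyl]-2-[4-methoxy-2,3-bis(methoxymethoxy)-5-(3-methylbut-2-en-1-yl)phenyl]prop-2-en-1-one F4.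
- HCl in methanol removes the four MOM groups, and the freed ring A ortho-hydroxyl closes ring C by oxa-Michael addition. The route is rejoined at 23; steps 14 and 15 are then not needed.

**Step 17.** Facial selectivity of the protonation may be poor, because the ortho-silyloxy group on ring B crowds C3 in a way the known 2-aryl cycloalkanone substrates do not, and the strong acid may partly re-enolise the product. Fallback, from 23 to 26: the racemate is resolved by preparative chromatography on a chiral stationary phase. This gives 26 and (3S)-3-[2,3-dihydroxy-4-methoxy-5-(3-methylbut-2-en-1-yl)phenyl]-7-hydroxychroman-4-one F5. F5 is racemised with Et3N in methanol back to 23 and resolved again.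

**Step 3.** Butyllithium may attack silicon of the spectator silyl ether, or silyl groups may exchange between molecules, so that both oxygens or the wrong one are triflated. Lithium chloride may also be lost from the ortho-chloroaryllithium before the silyl group has migrated. Fallback, from 3 to 7:
- After n-BuLi at −78 °C the mixture is quenched with aqueous NH4Cl to give 5-chloro-4-(trimethylsilyl)benzene-1,3-diol F6.
- One equivalent of MOMCl with i-Pr2NEt reacts at the hydroxyl not flanked by silicon, giving 3-chloro-5-(methoxymethoxy)-2-(trimethylsilyl)phenol F7.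
- Tf2O and pyridine at 0 °C triflate the hindered hydroxyl and give 7.

**Step 7.** Masking of the aldehyde may be incomplete, so that butyllithium adds to it, and the allylation may partly give the 1,1-dimethylallyl isomer by allylic transposition. Fallback, from 10 to 13: Stille coupling of 10 with tributyl(3-methylbut-2-en-1-yl)stannane, Pd(PPh3)4, DMF, 90 °C gives 13 directly without an organolithium; no new compound is made (F0).

**Step 14.** The palladium hydride may move the prenyl double bond into conjugation with ring B, or reduction may be slow. Fallback, from 21 to 22: Miyaura borylation (Pd(OAc)2, XPhos, bis(pinacolato)diboron, KOAc, dioxane, 90 °C) gives racemic 3-[4-methoxy-2,3-bis(methoxymethoxy)-5-(3-methylbut-2-en-1-yl)phenyl]-7-(methoxymethoxy)-5-(4,4,5,5-tetramethyl-1,3,2-dioxaborolan-2-yl)chroman-4-one F8. No hydride is involved. Protodeboronation of this ortho-acyl arylboronate with CsF in aqueous dioxane at 80 °C gives 22.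

## Further compounds

F1 | step 13 | N-methoxy-N-methyl-2-[4-methoxy-2,3-bis(methoxymethoxy)-5-(3-methylbut-2-en-1-yl)phenyl]acetamide | COCOc1c(CC(=O)N(C)OC)cc(CC=C(C)C)c(OC)c1OCOC
F2 | step 13 | 1-bromo-2,4-bis(methoxymethoxy)benzene | COCOc1ccc(Br)c(OCOC)c1
F3 | step 13 | 1-[2,4-bis(methoxymethoxy)phenyl]-2-[4-methoxy-2,3-bis(methoxymethoxy)-5-(3-methylbut-2-en-1-yl)phenyl]ethan-1-one | COCOc1ccc(C(=O)Cc2cc(CC=C(C)C)c(OC)c(OCOC)c2OCOC)c(OCOC)c1
F4 | step 13 | 1-[2,4-bis(methoxymethoxy)phenyl]-2-[4-methoxy-2,3-bis(methoxymethoxy)-5-(3-methylbut-2-en-1-yl)phenyl]prop-2-en-1-one | COCOc1ccc(C(=O)C(=C)c2cc(CC=C(C)C)c(OC)c(OCOC)c2OCOC)c(OCOC)c1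
F5 | step 17 | (3S)-3-[2,3-dihydroxy-4-methoxy-5-(3-methylbut-2-en-1-yl)phenyl]-7-hydroxychroman-4-one | COc1c(CC=C(C)C)cc([C@H]2COc3cc(O)ccc3C2=O)c(O)c1O
F6 | step 3 | 5-chloro-4-(trimethylsilyl)benzene-1,3-diol | Oc1cc(O)c([Si](C)(C)C)c(Cl)c1
F7 | step 3 | 3-chloro-5-(methoxymethoxy)-2-(trimethylsilyl)phenol | COCOc1cc(O)c([Si](C)(C)C)c(Cl)c1
F0 | step 7 | none | none
F8 | step 14 | racemic 3-[4-methoxy-2,3-bis(methoxymethoxy)-5-(3-methylbut-2-en-1-yl)phenyl]-7-(methoxymethoxy)-5-(4,4,5,5-tetramethyl-1,3,2-dioxaborolan-2-yl)chroman-4-one | COc1c(CC=C(C)C)cc(C2COc3cc(OCOC)cc(B4OC(C)(C)C(C)(C)O4)c3C2=O)c(OCOC)c1OCOC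
A1 | alternative 1 | (3R)-7-(tert-butyldimethylsilyloxy)-3-[2,3-bis(tert-butyldimethylsilyloxy)-4-methoxy-5-(3-methylbut-2-en-1-yl)phenyl]chroman-4-one | COc1c(CC=C(C)C)cc([C@@H]2COc3cc(O[Si](C)(C)C(C)(C)C)ccc3C2=O)c(O[Si](C)(C)C(C)(C)C)c1O[Si](C)(C)C(C)(C)C
A2 | alternative 1 | 2-diazo-1-[4-(tert-butyldimethylsilyloxy)-2-methoxyphenyl]-2-[2,3-bis(tert-butyldimethylsilyloxy)-4-methoxy-5-(3-methylbut-2-en-1-yl)phenyl]ethan-1-one | COc1cc(O[Si](C)(C)C(C)(C)C)ccc1C(=O)C(=[N+]=[N-])c1cc(CC=C(C)C)c(OC)c(O[Si](C)(C)C(C)(C)C)c1O[Si](C)(C)C(C)(C)C
A3 | alternative 2 | (3R)-3-[2-hydroxy-4-methoxy-3-(methoxymethoxy)-5-(3-methylbut-2-en-1-yl)phenyl]-7-(methoxymethoxy)chroman-4-one | COc1c(CC=C(C)C)cc([C@@H]2COc3cc(OCOC)ccc3C2=O)c(O)c1OCOC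
A4 | alternative 2 | 2-{2-acetoxy-2-[2-(tert-butyldimethylsilyloxy)-4-methoxy-3-(methoxymethoxy)-5-(3-methylbut-2-en-1-yl)phenyl]ethoxy}-4-(methoxymethoxy)benzaldehyde | COCOc1ccc(C=O)c(OCC(OC(C)=O)c2cc(CC=C(C)C)c(OC)c(OCOC)c2O[Si](C)(C)C(C)(C)C)c1
A5 | alternative 3 | (3R)-3-[4-methoxy-2,3-bis(methoxymethoxy)-5-(3-methylbut-2-en-1-yl)phenyl]-7-(methoxymethoxy)chroman-4-one | COc1c(CC=C(C)C)cc([C@@H]2COc3cc(OCOC)ccc3C2=O)c(OCOC)c1OCOC
A6 | alternative 3 | 1-[2-hydroxy-4-(methoxymethoxy)phenyl]-2-[4-methoxy-2,3-bis(methoxymethoxy)-5-(3-methylbut-2-en-1-yl)phenyl]prop-2-en-1-one | COCOc1ccc(C(=O)C(=C)c2cc(CC=C(C)C)c(OC)c(OCOC)c2OCOC)c(O)c1
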